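## Retrosynthetic overview

1. The strategy rests on the cis C4=C5 alkene conjugated with the C2=C3 enamide inside the 19-membered ansa ring (C1–C15, C16, C21, C20, N). It is traced back to a ring alkyne C4≡C5, closed by ring-closing alkyne metathesis of two methyl-capped alkynes and then semi-reduced. The arene C16–C21 is carried as a 3-amido-5-alkylphenol, and O21 is added last at its free para carbon C21 (Teuber oxidation, then reduction).
2. The diyne is the anilide (N–C1) of (Z)-2-methylhex-2-en-4-ynoic acid (C1–C4) and a C5–C20 aniline whose nitrogen comes from C–N coupling on an aryl chloride.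
3. The C5–C15 chain grows from the arene: aryllithium plus a C11–C15 Weinreb amide from an (S)-lactone, CBS reduction (C15), Evans aldol (C10–C11), Still–Gennari olefination (C8=C9), glycolate aldol (C6–C7), Corey–Fuchs homologation (C5 alkyne).
4. Ring order: the benzene ring is bought; the only ring formed is the 19-membered macrocycle, closed at C4–C5.

Key step: step 32

Remark: locants C1–C21 are those of the target (C1 amide carbonyl, C15 benzylic carbon, C16–C21 arene, N on C20); descriptors quoted with these locants are the CIP descriptors of the compound in question; Ar = 3-chloro-5-(triisopropylsilyloxy)phenyl. The potassium salt of phosphonate 23 is numbered once, where it first forms (step 16); when the same salt is made again in step 29 it is recorded among the compounds set free as a reagent made and consumed in the flask.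

## Route

Step 1
Reactants: 1 (S)-5-(hydroxymethyl)dihydrofuran-2(3H)-one
Product: 2 (S)-5-[(tert-butyldimethylsilyloxy)methyl]dihydrofuran-2(3H)-one
Conditions: TBSCl, imidazole, DMF, 0 °C to rt
Reagents that add atoms: tert-butyldimethylsilyl chloride, CC(C)(C)[Si](C)(C)Cl
Why: Imidazole-mediated silylation of the primary alcohol masks O11 as a TBS ether that tolerates the enolate and amide chemistry that follows.

Step 2
Reactants: 2 (S)-5-[(tert-butyldimethylsilyloxy)methyl]dihydrofuran-2(3H)-one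
Product: 4 (3R,5S)-5-[(tert-butyldimethylsilyloxy)methyl]-3-methyldihydrofuran-2(3H)-one (trans lactone), via lithium enolate 3 (not isolated)
Conditions: LiN(i-Pr)2, THF, −78 °C; MeI, −78 to −40 °C
Reagents that add atoms: iodomethane, CI
Why: Lactone enolate alkylation, in which MeI should approach anti to the C12 silyloxymethyl arm to give mainly the trans lactone; the epimer ratio is not critical because both epimers give the same enolate in step 3.

Step 3
Reactants: 4 (3R,5S)-5-[(tert-butyldimethylsilyloxy)methyl]-3-methyldihydrofuran-2(3H)-one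
Product: 6 (3S,5S)-5-[(tert-butyldimethylsilyloxy)methyl]-3-methyldihydrofuran-2(3H)-one (cis lactone), via lithium enolate 5 (not isolated)
Conditions: LiN(i-Pr)2, THF, −78 °C; AcOH in THF, −78 °C
Reagents that add atoms: none
Why: Kinetic protonation of the re-formed enolate on the face opposite the C12 side chain leaves the methyl group cis to it and so sets (14S); recovered 4 can be recycled through the same enolate.

Step 4
Reactants: 6 (3S,5S)-5-[(tert-butyldimethylsilyloxy)methyl]-3-methyldihydrofuran-2(3H)-one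
Product: 7 (2S,4S)-5-(tert-butyldimethylsilyloxy)-4-hydroxy-N-methoxy-N,2-dimethylpentanamide
Conditions: MeNH(OMe)·HCl, AlMe3, CH2Cl2, 0 °C to rt
Reagents that add atoms: N,O-dimethylhydroxylamine hydrochloride, CNOC.Cl
Why: Weinreb aminolysis of the lactone by the aluminium amide opens the ring at the acyl carbon without touching C14 and frees O12; the hydroxy amide is carried on at once to prevent relactonisation.

Step 5
Reactants: 7 (2S,4S)-5-(tert-butyldimethylsilyloxy)-4-hydroxy-N-methoxy-N,2-dimethylpentanamide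
Product: 8 (2S,4S)-5-(tert-butyldimethylsilyloxy)-N,4-dimethoxy-N,2-dimethylpentanamide (C11–C15 Weinreb amide)
Conditions: Me3OBF4, Proton Sponge, CH2Cl2, 0 °C to rt
Reagents that add atoms: trimethyloxonium tetrafluoroborate, C[O+](C)C.F[B-](F)(F)F
Why: O-methylation by the oxonium salt with a non-nucleophilic amine base forms the C12 methyl ether without an alkoxide, so silyl migration and lactonisation are avoided.

Step 6
Reactants: 9 3-bromo-5-chlorophenol
Product: 10 (3-bromo-5-chlorophenoxy)triisopropylsilane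
Conditions: TIPSCl, imidazole, DMF, rt
Reagents that add atoms: triisopropylsilyl chloride, CC(C)[Si](Cl)(C(C)C)C(C)C
Why: Silylation of the phenol gives an aryl TIPS ether that is inert to organolithiums, hydrides and mild acid and is kept until the end.

Step 7
Reactants: 10 (3-bromo-5-chlorophenoxy)triisopropylsilane; 8 (2S,4S)-5-(tert-butyldimethylsilyloxy)-N,4-dimethoxy-N,2-dimethylpentanamide
Product: 12 (2S,4S)-5-(tert-butyldimethylsilyloxy)-1-Ar-4-methoxy-2-methylpentan-1-one (C11–C15 aryl ketone), via aryllithium 11 (not isolated)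
Conditions: n-BuLi, THF, −78 °C; 8, −78 to −40 °C; aq. NH4Cl
Reagents that add atoms: none
Why: Bromine–lithium exchange is far faster than chlorine–lithium exchange, and the aryllithium adds once to the Weinreb amide because the chelated tetrahedral adduct persists until the quench (Weinreb ketone synthesis), leaving C14 untouched at low temperature.

Step 8
Reactants: 12 C11–C15 aryl ketone
Product: 13 (1R,2S,4S)-5-(tert-butyldimethylsilyloxy)-1-Ar-4-methoxy-2-methylpentan-1-ol
Conditions: 2-methyl-CBS-oxazaborolidine (enantiomer chosen for 15R), BH3·SMe2, THF, −20 °C; MeOH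
Reagents that add atoms: none
Why: Corey–Bakshi–Shibata reduction, in which the oxazaborolidine binds the ketone anti to the aryl group and delivers hydride to the face that gives the (15R)-carbinol; catalyst control is relied on to override the weak Felkin bias of C14.

Step 9
Reactants: 13 (1R,2S,4S)-5-(tert-butyldimethylsilyloxy)-1-Ar-4-methoxy-2-methylpentan-1-ol
Product: 14 tert-butyl{[(2S,4S,5R)-5-Ar-2,5-dimethoxy-4-methylpentyl]oxy}dimethylsilane
Conditions: MeOTf, 2,6-di-tert-butylpyridine, CH2Cl2, rt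
Reagents that add atoms: methyl trifluoromethanesulfonate, COS(=O)(=O)C(F)(F)F
Why: O-methylation of the hindered benzylic alcohol by methyl triflate with a hindered pyridine as acid scavenger proceeds at oxygen with retention at C15 and spares both silyl ethers.

Step 10
Reactants: 14 tert-butyl{[(2S,4S,5R)-5-Ar-2,5-dimethoxy-4-methylpentyl]oxy}dimethylsilane
Product: 15 (2S,4S,5R)-5-Ar-2,5-dimethoxy-4-methylpentan-1-ol
Conditions: CSA (cat.), MeOH/CH2Cl2, 0 °C
Reagents that add atoms: none
Why: Acid-catalysed methanolysis cleaves the primary alkyl TBS ether much faster than the aryl TIPS ether, which is stable to acid.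

Step 11
Reactants: 15 (2S,4S,5R)-5-Ar-2,5-dimethoxy-4-methylpentan-1-ol
Product: 16 (2S,4S,5R)-5-Ar-2,5-dimethoxy-4-methylpentanal (C11 aldehyde)
Conditions: Dess–Martin periodinane, pyridine, CH2Cl2, 0 °C to rt
Reagents that add atoms: none
Why: Buffered Dess–Martin oxidation gives the α-methoxy aldehyde under non-epimerising conditions; it is used directly.

Step 12
Reactants: 16 C11 aldehyde; 17 (R)-4-benzyl-3-propionyloxazolidin-2-one
Product: 19 (R)-4-benzyl-3-[(2R,3R,4S,6S,7R)-7-Ar-3-hydroxy-4,7-dimethoxy-2,6-dimethylheptanoyl]oxazolidin-2-one (C9–C15 syn aldol adduct), via boron enolate 18 (not isolated)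
Conditions: 17, Bu2BOTf, i-Pr2NEt, CH2Cl2, −78 to 0 °C; 16, −78 to 0 °C; pH 7 buffer, MeOH, H2O2, 0 °C
Reagents that add atoms: none
Why: Evans syn aldol, in which the Z(O)-boron enolate reacts through a closed Zimmerman–Traxler transition state and the benzyl group of the (R)-auxiliary blocks one enolate face, setting C10 and C11 syn with the (11R) carbinol; this sense is reinforced by the 1,2-anti preference of the α-methoxy aldehyde.

Step 13
Reactants: 19 C9–C15 syn aldol adduct
Product: 20 (R)-4-benzyl-3-[(2R,3R,4S,6S,7R)-7-Ar-3,4,7-trimethoxy-2,6-dimethylheptanoyl]oxazolidin-2-one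
Conditions: Me3OBF4, Proton Sponge, CH2Cl2, 0 °C to rt
Reagents that add atoms: trimethyloxonium tetrafluoroborate, C[O+](C)C.F[B-](F)(F)F
Why: Oxonium-salt O-methylation of the β-hydroxy imide under non-basic conditions installs the C11 methyl ether without retro-aldol cleavage or C10 epimerisation.

Step 14
Reactants: 20 C11 methyl ether imide
Product: 21 (2S,3R,4S,6S,7R)-7-Ar-3,4,7-trimethoxy-2,6-dimethylheptan-1-ol
Conditions: LiBH4, MeOH (1 equiv), THF, 0 °C
Reagents that add atoms: none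
Why: Reductive cleavage of the imide at the exocyclic carbonyl by LiBH4 releases the C9 primary alcohol and the recoverable auxiliary and does not touch the aryl chloride or the silyl ether.

Step 15
Reactants: 21 (2S,3R,4S,6S,7R)-7-Ar-3,4,7-trimethoxy-2,6-dimethylheptan-1-ol
Product: 22 (2R,3R,4S,6S,7R)-7-Ar-3,4,7-trimethoxy-2,6-dimethylheptanal (C9 aldehyde)
Conditions: Dess–Martin periodinane, pyridine, CH2Cl2, 0 °C to rt
Reagents that add atoms: none
Why: Buffered Dess–Martin oxidation gives the α-methyl aldehyde without epimerisation at C10 or β-elimination of methanol; it is used directly.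

Step 16
Reactants: 22 C9 aldehyde; 23 ethyl 2-[bis(2,2,2-trifluoroethoxy)phosphoryl]propanoate
Product: 25 ethyl (2Z,4S,5R,6S,8S,9R)-9-Ar-5,6,9-trimethoxy-2,4,8-trimethylnon-2-enoate (C7–C15 Z-enoate), via potassium phosphonate 24 (not isolated)
Conditions: 23, KN(SiMe3)2, 18-crown-6, THF, −78 °C; then 22
Reagents that add atoms: none
Why: Still–Gennari olefination, in which the trifluoroethyl phosphonate anion with a crown-separated potassium ion eliminates rapidly from the kinetic adduct so that the ester and C10 end up cis (8Z); the cold, weakly basic medium should not epimerise C10.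

Step 17
Reactants: 25 C7–C15 Z-enoate
Product: 26 (2Z,4S,5R,6S,8S,9R)-9-Ar-5,6,9-trimethoxy-2,4,8-trimethylnon-2-en-1-ol
Conditions: i-Bu2AlH, CH2Cl2, −78 °C
Reagents that add atoms: none
Why: 1,2-Reduction of the enoate by the aluminium hydride gives the allylic alcohol with the 8Z geometry unchanged.

Step 18
Reactants: 26 (2Z)-allylic alcohol
Product: 27 (2Z,4S,5R,6S,8S,9R)-9-Ar-5,6,9-trimethoxy-2,4,8-trimethylnon-2-enal (C7 Z-enal)
Conditions: Dess–Martin periodinane, pyridine, CH2Cl2, 0 °C; used at once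
Reagents that add atoms: none
Why: Buffered Dess–Martin oxidation under neutral, cold conditions gives the trisubstituted (Z)-enal; immediate use limits Z to E isomerisation.

Step 19
Reactants: 28 (R)-4-benzyloxazolidin-2-one; 29 methoxyacetyl chloride
Product: 31 (R)-4-benzyl-3-(2-methoxyacetyl)oxazolidin-2-one, via lithium oxazolidinide 30 (not isolated)
Conditions: n-BuLi, THF, −78 °C; 29, −78 to 0 °C
Reagents that add atoms: none
Why: N-acylation of the lithiated oxazolidinone with the acid chloride gives the glycolate imide that carries C5, C6 and the C6 methoxy group.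

Step 20
Reactants: 27 C7 Z-enal; 31 (R)-4-benzyl-3-(2-methoxyacetyl)oxazolidin-2-one
Product: 33 (R)-4-benzyl-3-[(2R,3S,4Z,6S,7R,8S,10S,11R)-11-Ar-3-hydroxy-2,7,8,11-tetramethoxy-4,6,10-trimethylundec-4-enoyl]oxazolidin-2-one (C5–C15 syn glycolate aldol adduct), via boron enolate 32 (not isolated)
Conditions: 31, Bu2BOTf, Et3N, CH2Cl2, −78 to 0 °C; 27, −78 to −20 °C; pH 7 buffer, MeOH, H2O2, 0 °C
Reagents that add atoms: none
Why: Evans syn glycolate aldol, in which the Z(O)-boron enolate adds 1,2 to the enal through a chair transition state under control of the (R)-auxiliary, setting C6 and C7 syn with the (7S) carbinol and the C6 methoxy configuration of the target; the low temperature preserves the 8Z geometry.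

Step 21
Reactants: 33 C5–C15 syn glycolate aldol adduct
Product: 34 C7 triethylsilyl ether of 33 (6R,7S,8Z,10S,11R,12S,14S,15R)
Conditions: TESOTf, 2,6-lutidine, CH2Cl2, −78 °C
Reagents that add atoms: triethylsilyl trifluoromethanesulfonate, CC[Si](CC)(CC)OS(=O)(=O)C(F)(F)F
Why: Silylation of the allylic secondary alcohol with the silyl triflate gives a TES ether that can later be removed in the presence of the aryl TIPS ether.

Step 22
Reactants: 34 C7 triethylsilyl ether imide
Product: 35 C5 primary alcohol (6S,7S,8Z,10S,11R,12S,14S,15R): 11-Ar-2,7,8,11-tetramethoxy-4,6,10-trimethyl-3-(triethylsilyloxy)undec-4-en-1-ol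
Conditions: LiBH4, MeOH (1 equiv), THF, 0 °C
Reagents that add atoms: none
Why: Reductive removal of the auxiliary by LiBH4 at the exocyclic carbonyl gives the C5 alcohol without disturbing C6 or the silyl ethers.

Step 23
Reactants: 35 C5 primary alcohol
Product: 36 C5 aldehyde (6R,7S,8Z,10S,11R,12S,14S,15R)
Conditions: Dess–Martin periodinane, pyridine, CH2Cl2, 0 °C to rt
Reagents that add atoms: none
Why: Buffered Dess–Martin oxidation gives the α-methoxy-β-silyloxy aldehyde without epimerisation at C6; it is used directly.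

Step 24
Reactants: 36 C5 aldehyde
Product: 37 1,1-dibromoolefin at C5 (6S,7S,8Z,10S,11R,12S,14S,15R)
Conditions: CBr4, PPh3, Et3N, CH2Cl2, −78 to 0 °C
Reagents that add atoms: carbon tetrabromide, BrC(Br)(Br)Br
Why: First stage of the Corey–Fuchs homologation (Wittig-type dibromo-olefination); the amine buffer protects the TES ether and the C6 centre from HBr.

Step 25
Reactants: 37 1,1-dibromoolefin
Product: 39 C5–C15 methyl-capped alkyne aryl chloride (6S,7S,8Z,10S,11R,12S,14S,15R), via lithium acetylide 38 (not isolated)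
Conditions: n-BuLi (2.1 equiv), THF, −78 °C; MeI, −78 °C to rt
Reagents that add atoms: iodomethane, CI
Why: Second stage of the Corey–Fuchs homologation, in which bromine–lithium exchange, 1,2-shift to the alkyne and deprotonation give the lithium acetylide that is C-methylated; the aryl chloride does not exchange at −78 °C.

Step 26
Reactants: 39 C5–C15 methyl-capped alkyne aryl chloride
Product: 40 N-(diphenylmethylene)aniline at C20 (aryl chloride replaced by N=CPh2)
Conditions: Ph2C=NH, Pd2(dba)3 (zerovalent palladium), XPhos, K3PO4, toluene, 90 °C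
Reagents that add atoms: benzophenone imine, N=C(c1ccccc1)c1ccccc1
Why: Buchwald–Hartwig amination with benzophenone imine as ammonia surrogate, in which the bulky biaryl phosphine enables oxidative addition of the aryl chloride and the weak phosphate base spares both silyl ethers and the internal alkyne.

Step 27
Reactants: 40 N-(diphenylmethylene)aniline
Product: 41 C5–C20 aniline (free NH2 on C20; TES on O7, TIPS on O18)
Conditions: NH2OH·HCl, NaOAc, MeOH/THF, rt
Reagents that add atoms: none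
Why: Transimination with hydroxylamine in acetate buffer releases the primary aniline near neutrality, so the TES ether should survive.

Step 28
Reactants: 42 but-2-yn-1-ol
Product: 43 but-2-ynal
Conditions: MnO2, CH2Cl2, rt; filtered solution used directly
Reagents that add atoms: none
Why: Heterogeneous MnO2 oxidation of the propargylic alcohol gives the volatile ynal, which is used in solution.

Step 29
Reactants: 43 but-2-ynal; 23 ethyl 2-[bis(2,2,2-trifluoroethoxy)phosphoryl]propanoate
Product: 44 ethyl (Z)-2-methylhex-2-en-4-ynoate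
Conditions: 23, KN(SiMe3)2, 18-crown-6, THF, −78 °C; then 43
Reagents that add atoms: none
Why: Still–Gennari olefination, for which the potassium salt of 23 is made afresh in the flask exactly as in step 16 and consumed, places the ester cis to the alkynyl group (2Z) by fast elimination from the kinetic adduct.

Step 30
Reactants: 44 ethyl (Z)-2-methylhex-2-en-4-ynoate
Product: 45 (Z)-2-methylhex-2-en-4-ynoic acid
Conditions: LiOH, THF/H2O, 0 °C to rt; then 1 M HCl to pH 3, 0 °C
Reagents that add atoms: lithium hydroxide, [Li+].[OH-]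
Why: Saponification by acyl substitution leaves the Z-enyne intact, and cold, brief acidification avoids cyclisation of the enynoic acid.

Step 31
Reactants: 41 C5–C20 aniline; 45 (Z)-2-methylhex-2-en-4-ynoic acid
Product: 47 acyclic diyne anilide (2Z,6S,7S,8Z,10S,11R,12S,14S,15R), via acid chloride 46 (not isolated)
Conditions: 45, 1-chloro-N,N,2-trimethylprop-1-en-1-amine, CH2Cl2, 0 °C to rt; then 41, pyridine, CH2Cl2, 0 °C
Reagents that add atoms: none
Why: The α-chloroenamine forms the acid chloride under neutral conditions and the unhindered aniline is then N-acylated (Schotten–Baumann-type amide formation), which avoids activating agents that would isomerise the 2Z olefin.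

Step 32
Reactants: 47 acyclic diyne anilide
Product: 48 19-membered 2-en-4-ynamide macrocycle (2Z,6S,7S,8Z,10S,11R,12S,14S,15R; TES on O7, TIPS on O18)
Conditions: Mo(≡CC6H4OMe-4)(OSiPh3)3 (cat.), 5 Å molecular sieves, toluene, 2 mM, rt to 60 °C
Reagents that add atoms: none
Why: Ring-closing alkyne metathesis: the molybdenum alkylidyne adds [2+2] to one methyl-capped alkyne, the metallacyclobutadiene cycloreverts to leave the substrate on molybdenum, and a second, intramolecular [2+2]/cycloreversion with the other methyl alkyne forms C4≡C5 and expels but-2-yne, which the sieves trap to drive the equilibrium. The closest known reaction type is macrocyclisation of diynes to conjugated 1,3-enynes with molybdenum alkylidyne silanolate catalysts. The 19-membered ring closes end to end at C4–C5, between two unhindered sp carbons, with the alkyne endocyclic. No stereocentre is created, and the seven sp3 centres and the 2Z and 8Z olefins are spectators because the alkylidyne does not engage C=C bonds. The step needs cyclisation over acyclic oligomerisation and alkyne over alkene chemoselectivity: high dilution with removal of but-2-yne secures the first, the inertness of the catalyst to olefins the second, and the only protic site, the anilide N–H, is tolerated by the silanolate ligand set. The meta-bridged arene and the two Z olefins pre-bend the chain towards closure.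

Step 33
Reactants: 48 19-membered 2-en-4-ynamide macrocycle
Product: 49 (2Z,4Z,8Z)-macrocyclic dienamide (TES on O7, TIPS on O18)
Conditions: Zn(Cu/Ag), MeOH/H2O, rt to 45 °C
Reagents that add atoms: none
Why: Semi-reduction of the conjugated alkyne on activated zinc (Boland reduction) delivers two hydrogens syn to give the cis C4=C5 alkene, without over-reduction and without touching the isolated trisubstituted olefin.

Step 34
Reactants: 49 (2Z,4Z,8Z)-macrocyclic dienamide
Product: 50 C7 alcohol macrocycle (TIPS on O18)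
Conditions: HF·pyridine, pyridine, THF, 0 °C
Reagents that add atoms: none
Why: Buffered fluoride-mediated desilylation cleaves the secondary alkyl TES ether selectively, while the aryl TIPS ether is retained under these mildly acidic conditions.

Step 35
Reactants: 50 C7 alcohol macrocycle
Product: 52 C7 primary carbamate macrocycle (TIPS on O18), via trichloroacetyl carbamate 51 (not isolated)
Conditions: Cl3CC(O)NCO, CH2Cl2, 0 °C; then K2CO3, MeOH, 0 °C
Reagents that add atoms: trichloroacetyl isocyanate, O=C=NC(=O)C(Cl)(Cl)Cl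
Why: Addition of the alcohol to the acyl isocyanate followed by methanolysis of the activated trichloroacetyl imide gives the primary carbamate; the anilide N–H is too unreactive to compete and the aryl TIPS ether is far more base-stable than the imide.

Step 36
Reactants: 52 C7 primary carbamate macrocycle
Product: 53 macrocyclic 3-amido-5-alkylphenol (free O18–H, C21–H)
Conditions: Bu4NF, AcOH, THF, 0 °C
Reagents that add atoms: none
Why: Fluoride cleavage of the aryl silyl ether, buffered with acetic acid so that the phenoxide and basic fluoride do not attack the carbamate.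

Step 37
Reactants: 53 macrocyclic 3-amido-5-alkylphenol
Product: 54 macrocyclic 1,4-benzoquinone (C18=O, C21=O)
Conditions: (KO3S)2NO, KH2PO4 buffer (pH 6–7), acetone/H2O, 0 °C to rt
Reagents that add atoms: potassium nitrosodisulfonate, [K+].[K+].[O]N(S(=O)(=O)[O-])S(=O)(=O)[O-]
Why: Teuber oxidation, in which one nitrosodisulfonate radical abstracts the phenolic hydrogen, a second couples through oxygen at the free para carbon C21 and loss of imidodisulfonate gives the 1,4-quinone; para attack is the normal course when that position is unsubstituted.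

Step 38
Reactants: 54 macrocyclic 1,4-benzoquinone
Product: 55 CNP0109452.1, the (2Z,4Z,8Z) hydroquinone (6S,7S,10S,11R,12S,14S,15R)
Conditions: Na2S2O4, EtOAc/H2O, rt, under argon
Reagents that add atoms: none
Why: Two-electron reduction of the quinone by dithionite gives the hydroquinone, which is worked up and stored under argon to prevent re-oxidation.

## Compound list

1 | (S)-5-(hydroxymethyl)dihydrofuran-2(3H)-one | OC[C@@H]1CCC(=O)O1 | starting material
2 | (S)-5-[(tert-butyldimethylsilyloxy)methyl]dihydrofuran-2(3H)-one | CC(C)(C)[Si](C)(C)OC[C@@H]1CCC(=O)O1 | intermediate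
3 | lithium enolate of 2 | CC(C)(C)[Si](C)(C)OC[C@@H]1CC=C(O[Li])O1 | intermediate
4 | (3R,5S)-5-[(tert-butyldimethylsilyloxy)methyl]-3-methyldihydrofuran-2(3H)-one (trans) | CC(C)(C)[Si](C)(C)OC[C@@H]1C[C@@H](C)C(=O)O1 | intermediate
5 | lithium enolate of 4 | CC(C)(C)[Si](C)(C)OC[C@@H]1CC(C)=C(O[Li])O1 | intermediate
6 | (3S,5S)-5-[(tert-butyldimethylsilyloxy)methyl]-3-methyldihydrofuran-2(3H)-one (cis) | CC(C)(C)[Si](C)(C)OC[C@@H]1C[C@H](C)C(=O)O1 | intermediate
7 | (2S,4S)-5-(tert-butyldimethylsilyloxy)-4-hydroxy-N-methoxy-N,2-dimethylpentanamide | CC(C)(C)[Si](C)(C)OC[C@@H](O)C[C@H](C)C(=O)N(C)OC | intermediate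
8 | (2S,4S)-5-(tert-butyldimethylsilyloxy)-N,4-dimethoxy-N,2-dimethylpentanamide | CC(C)(C)[Si](C)(C)OC[C@@H](OC)C[C@H](C)C(=O)N(C)OC | intermediate
9 | 3-bromo-5-chlorophenol | Oc1cc(Cl)cc(Br)c1 | starting material
10 | (3-bromo-5-chlorophenoxy)triisopropylsilane | CC(C)[Si](C(C)C)(C(C)C)Oc1cc(Cl)cc(Br)c1 | intermediate
11 | [3-chloro-5-(triisopropylsilyloxy)phenyl]lithium | [Li]c1cc(Cl)cc(O[Si](C(C)C)(C(C)C)C(C)C)c1 | intermediate
12 | (2S,4S)-5-(tert-butyldimethylsilyloxy)-1-[3-chloro-5-(triisopropylsilyloxy)phenyl]-4-methoxy-2-methylpentan-1-one | CC(C)(C)[Si](C)(C)OC[C@@H](OC)C[C@H](C)C(=O)c1cc(O[Si](C(C)C)(C(C)C)C(C)C)cc(Cl)c1 | intermediate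
13 | (1R,2S,4S)-5-(tert-butyldimethylsilyloxy)-1-[3-chloro-5-(triisopropylsilyloxy)phenyl]-4-methoxy-2-methylpentan-1-ol | CC(C)(C)[Si](C)(C)OC[C@@H](OC)C[C@H](C)[C@@H](O)c1cc(O[Si](C(C)C)(C(C)C)C(C)C)cc(Cl)c1 | intermediate
14 | tert-butyl{[(2S,4S,5R)-5-Ar-2,5-dimethoxy-4-methylpentyl]oxy}dimethylsilane | CC(C)(C)[Si](C)(C)OC[C@@H](OC)C[C@H](C)[C@@H](OC)c1cc(O[Si](C(C)C)(C(C)C)C(C)C)cc(Cl)c1 | intermediate
15 | (2S,4S,5R)-5-Ar-2,5-dimethoxy-4-methylpentan-1-ol | OC[C@@H](OC)C[C@H](C)[C@@H](OC)c1cc(O[Si](C(C)C)(C(C)C)C(C)C)cc(Cl)c1 | intermediate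
16 | (2S,4S,5R)-5-Ar-2,5-dimethoxy-4-methylpentanal | O=C[C@@H](OC)C[C@H](C)[C@@H](OC)c1cc(O[Si](C(C)C)(C(C)C)C(C)C)cc(Cl)c1 | intermediate
17 | (R)-4-benzyl-3-propionyloxazolidin-2-one | CCC(=O)N1[C@H](Cc2ccccc2)COC1=O | starting material
18 | dibutylboron (Z)-enolate of 17 | C/C=C(\OB(CCCC)CCCC)N1[C@H](Cc2ccccc2)COC1=O | intermediate
19 | (R)-4-benzyl-3-[(2R,3R,4S,6S,7R)-7-Ar-3-hydroxy-4,7-dimethoxy-2,6-dimethylheptanoyl]oxazolidin-2-one | O[C@H]([C@@H](C)C(=O)N1[C@H](Cc2ccccc2)COC1=O)[C@@H](OC)C[C@H](C)[C@@H](OC)c1cc(O[Si](C(C)C)(C(C)C)C(C)C)cc(Cl)c1 | intermediate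
20 | (R)-4-benzyl-3-[(2R,3R,4S,6S,7R)-7-Ar-3,4,7-trimethoxy-2,6-dimethylheptanoyl]oxazolidin-2-one | CO[C@H]([C@@H](C)C(=O)N1[C@H](Cc2ccccc2)COC1=O)[C@@H](OC)C[C@H](C)[C@@H](OC)c1cc(O[Si](C(C)C)(C(C)C)C(C)C)cc(Cl)c1 | intermediate
21 | (2S,3R,4S,6S,7R)-7-Ar-3,4,7-trimethoxy-2,6-dimethylheptan-1-ol | OC[C@H](C)[C@@H](OC)[C@@H](OC)C[C@H](C)[C@@H](OC)c1cc(O[Si](C(C)C)(C(C)C)C(C)C)cc(Cl)c1 | intermediate
22 | (2R,3R,4S,6S,7R)-7-Ar-3,4,7-trimethoxy-2,6-dimethylheptanal | O=C[C@H](C)[C@@H](OC)[C@@H](OC)C[C@H](C)[C@@H](OC)c1cc(O[Si](C(C)C)(C(C)C)C(C)C)cc(Cl)c1 | intermediate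
23 | ethyl 2-[bis(2,2,2-trifluoroethoxy)phosphoryl]propanoate | CCOC(=O)C(C)P(=O)(OCC(F)(F)F)OCC(F)(F)F | starting material
24 | potassium salt of 23 (phosphonate carbanion) | CCOC(=O)[C-](C)P(=O)(OCC(F)(F)F)OCC(F)(F)F.[K+] | intermediate
25 | ethyl (2Z,4S,5R,6S,8S,9R)-9-Ar-5,6,9-trimethoxy-2,4,8-trimethylnon-2-enoate | CCOC(=O)/C(C)=C\[C@H](C)[C@@H](OC)[C@@H](OC)C[C@H](C)[C@@H](OC)c1cc(O[Si](C(C)C)(C(C)C)C(C)C)cc(Cl)c1 | intermediate
26 | (2Z,4S,5R,6S,8S,9R)-9-Ar-5,6,9-trimethoxy-2,4,8-trimethylnon-2-en-1-ol | OC/C(C)=C\[C@H](C)[C@@H](OC)[C@@H](OC)C[C@H](C)[C@@H](OC)c1cc(O[Si](C(C)C)(C(C)C)C(C)C)cc(Cl)c1 | intermediate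
27 | (2Z,4S,5R,6S,8S,9R)-9-Ar-5,6,9-trimethoxy-2,4,8-trimethylnon-2-enal | O=C/C(C)=C\[C@H](C)[C@@H](OC)[C@@H](OC)C[C@H](C)[C@@H](OC)c1cc(O[Si](C(C)C)(C(C)C)C(C)C)cc(Cl)c1 | intermediate
28 | (R)-4-benzyloxazolidin-2-one | O=C1N[C@H](Cc2ccccc2)CO1 | starting material
29 | methoxyacetyl chloride | COCC(Cl)=O | starting material
30 | lithium salt of 28 | [Li]N1[C@H](Cc2ccccc2)COC1=O | intermediate
31 | (R)-4-benzyl-3-(2-methoxyacetyl)oxazolidin-2-one | COCC(=O)N1[C@H](Cc2ccccc2)COC1=O | intermediate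
32 | dibutylboron (Z)-enolate of 31 | CO/C=C(\OB(CCCC)CCCC)N1[C@H](Cc2ccccc2)COC1=O | intermediate
33 | (R)-4-benzyl-3-[(2R,3S,4Z,6S,7R,8S,10S,11R)-11-Ar-3-hydroxy-2,7,8,11-tetramethoxy-4,6,10-trimethylundec-4-enoyl]oxazolidin-2-one | O=C1OC[C@@H](Cc2ccccc2)N1C(=O)[C@H](OC)[C@@H](O)/C(C)=C\[C@H](C)[C@@H](OC)[C@@H](OC)C[C@H](C)[C@@H](OC)c1cc(O[Si](C(C)C)(C(C)C)C(C)C)cc(Cl)c1 | intermediate
34 | C7 triethylsilyl ether of 33 (6R,7S,8Z,10S,11R,12S,14S,15R) | O=C1OC[C@@H](Cc2ccccc2)N1C(=O)[C@H](OC)[C@@H](O[Si](CC)(CC)CC)/C(C)=C\[C@H](C)[C@@H](OC)[C@@H](OC)C[C@H](C)[C@@H](OC)c1cc(O[Si](C(C)C)(C(C)C)C(C)C)cc(Cl)c1 | intermediate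
35 | C5 primary alcohol, 11-Ar-2,7,8,11-tetramethoxy-4,6,10-trimethyl-3-(triethylsilyloxy)undec-4-en-1-ol (6S,7S,8Z,10S,11R,12S,14S,15R) | OC[C@H](OC)[C@@H](O[Si](CC)(CC)CC)/C(C)=C\[C@H](C)[C@@H](OC)[C@@H](OC)C[C@H](C)[C@@H](OC)c1cc(O[Si](C(C)C)(C(C)C)C(C)C)cc(Cl)c1 | intermediate
36 | C5 aldehyde (6R,7S,8Z,10S,11R,12S,14S,15R) | O=C[C@H](OC)[C@@H](O[Si](CC)(CC)CC)/C(C)=C\[C@H](C)[C@@H](OC)[C@@H](OC)C[C@H](C)[C@@H](OC)c1cc(O[Si](C(C)C)(C(C)C)C(C)C)cc(Cl)c1 | intermediate
37 | 1,1-dibromoolefin at C5 (6S,7S,8Z,10S,11R,12S,14S,15R) | BrC(Br)=C[C@H](OC)[C@@H](O[Si](CC)(CC)CC)/C(C)=C\[C@H](C)[C@@H](OC)[C@@H](OC)C[C@H](C)[C@@H](OC)c1cc(O[Si](C(C)C)(C(C)C)C(C)C)cc(Cl)c1 | intermediate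
38 | lithium acetylide at C5 | [Li]C#C[C@H](OC)[C@@H](O[Si](CC)(CC)CC)/C(C)=C\[C@H](C)[C@@H](OC)[C@@H](OC)C[C@H](C)[C@@H](OC)c1cc(O[Si](C(C)C)(C(C)C)C(C)C)cc(Cl)c1 | intermediate
39 | C5–C15 methyl-capped alkyne aryl chloride (6S,7S,8Z,10S,11R,12S,14S,15R) | CC#C[C@H](OC)[C@@H](O[Si](CC)(CC)CC)/C(C)=C\[C@H](C)[C@@H](OC)[C@@H](OC)C[C@H](C)[C@@H](OC)c1cc(O[Si](C(C)C)(C(C)C)C(C)C)cc(Cl)c1 | intermediate
40 | N-(diphenylmethylene)aniline at C20 | CC#C[C@H](OC)[C@@H](O[Si](CC)(CC)CC)/C(C)=C\[C@H](C)[C@@H](OC)[C@@H](OC)C[C@H](C)[C@@H](OC)c1cc(O[Si](C(C)C)(C(C)C)C(C)C)cc(N=C(c2ccccc2)c2ccccc2)c1 | intermediate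
41 | C5–C20 aniline | CC#C[C@H](OC)[C@@H](O[Si](CC)(CC)CC)/C(C)=C\[C@H](C)[C@@H](OC)[C@@H](OC)C[C@H](C)[C@@H](OC)c1cc(O[Si](C(C)C)(C(C)C)C(C)C)cc(N)c1 | intermediate
42 | but-2-yn-1-ol | CC#CCO | starting material
43 | but-2-ynal | CC#CC=O | intermediate
44 | ethyl (Z)-2-methylhex-2-en-4-ynoate | CCOC(=O)/C(C)=C\C#CC | intermediate
45 | (Z)-2-methylhex-2-en-4-ynoic acid | CC#C/C=C(/C)C(=O)O | intermediate
46 | (Z)-2-methylhex-2-en-4-ynoyl chloride | CC#C/C=C(/C)C(Cl)=O | intermediate
47 | acyclic diyne anilide (2Z,6S,7S,8Z,10S,11R,12S,14S,15R) | CC#C[C@H](OC)[C@@H](O[Si](CC)(CC)CC)/C(C)=C\[C@H](C)[C@@H](OC)[C@@H](OC)C[C@H](C)[C@@H](OC)c1cc(O[Si](C(C)C)(C(C)C)C(C)C)cc(c1)NC(=O)/C(C)=C\C#CC | intermediate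
48 | 19-membered 2-en-4-ynamide macrocycle (TES on O7, TIPS on O18) | CO[C@H]1[C@@H](OC)C[C@H](C)[C@@H](OC)c2cc(O[Si](C(C)C)(C(C)C)C(C)C)cc(c2)NC(=O)/C(C)=C\C#C[C@H](OC)[C@@H](O[Si](CC)(CC)CC)/C(C)=C\[C@@H]1C | intermediate
49 | (2Z,4Z,8Z)-macrocyclic dienamide (TES on O7, TIPS on O18) | CO[C@H]1[C@@H](OC)C[C@H](C)[C@@H](OC)c2cc(O[Si](C(C)C)(C(C)C)C(C)C)cc(c2)NC(=O)/C(C)=C\C=C/[C@H](OC)[C@@H](O[Si](CC)(CC)CC)/C(C)=C\[C@@H]1C | intermediate
50 | C7 alcohol macrocycle (TIPS on O18) | CO[C@H]1[C@@H](OC)C[C@H](C)[C@@H](OC)c2cc(O[Si](C(C)C)(C(C)C)C(C)C)cc(c2)NC(=O)/C(C)=C\C=C/[C@H](OC)[C@@H](O)/C(C)=C\[C@@H]1C | intermediate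
51 | C7 N-trichloroacetyl carbamate macrocycle | CO[C@H]1[C@@H](OC)C[C@H](C)[C@@H](OC)c2cc(O[Si](C(C)C)(C(C)C)C(C)C)cc(c2)NC(=O)/C(C)=C\C=C/[C@H](OC)[C@@H](OC(=O)NC(=O)C(Cl)(Cl)Cl)/C(C)=C\[C@@H]1C | intermediate
52 | C7 primary carbamate macrocycle (TIPS on O18) | CO[C@H]1[C@@H](OC)C[C@H](C)[C@@H](OC)c2cc(O[Si](C(C)C)(C(C)C)C(C)C)cc(c2)NC(=O)/C(C)=C\C=C/[C@H](OC)[C@@H](OC(N)=O)/C(C)=C\[C@@H]1C | intermediate
53 | macrocyclic 3-amido-5-alkylphenol | CO[C@H]1[C@@H](OC)C[C@H](C)[C@@H](OC)c2cc(O)cc(c2)NC(=O)/C(C)=C\C=C/[C@H](OC)[C@@H](OC(N)=O)/C(C)=C\[C@@H]1C | intermediate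
54 | macrocyclic 1,4-benzoquinone (C18=O, C21=O) | CO[C@H]1[C@@H](OC)C[C@H](C)[C@@H](OC)C2=CC(=O)C=C(C2=O)NC(=O)/C(C)=C\C=C/[C@H](OC)[C@@H](OC(N)=O)/C(C)=C\[C@@H]1C | intermediate
55 | CNP0109452.1, (2Z,4Z,8Z) hydroquinone (6S,7S,10S,11R,12S,14S,15R) | CO[C@H]1[C@@H](OC)C[C@H](C)[C@@H](OC)c2cc(O)cc(c2O)NC(=O)/C(C)=C\C=C/[C@H](OC)[C@@H](OC(N)=O)/C(C)=C\[C@@H]1C | target

## Step count and risks

Total step count: 38.
Longest linear sequence: 33 steps (1 to 55 through steps 1–5, 7–18, 20–27 and 31–38).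

Steps most likely to fail:

1. Step 32 (ring-closing alkyne metathesis). Acyclic diyne oligomerisation may outrun closure of the 19-membered ring, and the catalyst may be slowed by binding to the anilide or the propargylic ether. The fallback closes the ring at N–C1 instead of C4≡C5. It sets out from dibromoolefin 37. Treatment with n-BuLi (2.1 equiv, THF, −78 °C) and then DMF should give the C4 ynal F1. Still–Gennari olefination with 23 (KN(SiMe3)2, 18-crown-6, THF, −78 °C) should give the ethyl (2Z)-2-methyl-2-en-4-ynoate aryl chloride F2. Amination with Ph2C=NH under the conditions of step 26 should give the N-(diphenylmethylene)aniline ester F3, and NH2OH·HCl/NaOAc the anilino ester F4. Me3SnOH in 1,2-dichloroethane at 70 °C should give the seco amino acid F5 with both silyl ethers intact. Macrolactamisation (BOP-Cl, i-Pr2NEt, toluene, high dilution) would then give macrocycle 48, where the route is rejoined at step 33.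

2. Step 37 (Teuber oxidation). Radical coupling may occur at an ortho carbon (C17 or C19) instead of the hindered para carbon C21, and the electron-rich dienamide may be oxidised as well. The fallback replaces the radical oxidation by a two-electron dearomatisation. It sets out from phenol 53. PhI(OAc)2 (2.2 equiv) in MeOH at 0 °C should add methanol twice at the para carbon and give the quinone monoketal F6 (4,4-dimethoxycyclohexa-2,5-dienone with the ketal carbon at C21). Aqueous oxalic acid in THF should then hydrolyse the ketal to quinone 54, where the route is rejoined at step 38.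

3. Step 8 (CBS reduction). The catalyst has to work against the Felkin preference of the C14 centre, so facial selectivity may be eroded, and partial enolisation may scramble C14. The fallback uses substrate control followed by inversion. It sets out from ketone 12. LiBH(s-Bu)3 in THF at −78 °C should give the Felkin (15S)-alcohol F7. Mitsunobu reaction (PPh3, DIAD, 4-nitrobenzoic acid, toluene, 0 °C to rt) should invert C15 and give the (15R)-4-nitrobenzoate F8. LiBH4 in THF should cleave the ester to alcohol 13, where the route is rejoined at step 9.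

## Further compounds

F1 | step 32 | C4 ynal on the C5 alkyne (6S,7S,8Z,10S,11R,12S,14S,15R) | O=CC#C[C@H](OC)[C@@H](O[Si](CC)(CC)CC)/C(C)=C\[C@H](C)[C@@H](OC)[C@@H](OC)C[C@H](C)[C@@H](OC)c1cc(O[Si](C(C)C)(C(C)C)C(C)C)cc(Cl)c1
F2 | step 32 | ethyl (2Z)-2-methyl-2-en-4-ynoate aryl chloride, C1–C15 | CCOC(=O)/C(C)=C\C#C[C@H](OC)[C@@H](O[Si](CC)(CC)CC)/C(C)=C\[C@H](C)[C@@H](OC)[C@@H](OC)C[C@H](C)[C@@H](OC)c1cc(O[Si](C(C)C)(C(C)C)C(C)C)cc(Cl)c1
F3 | step 32 | N-(diphenylmethylene)aniline ester | CCOC(=O)/C(C)=C\C#C[C@H](OC)[C@@H](O[Si](CC)(CC)CC)/C(C)=C\[C@H](C)[C@@H](OC)[C@@H](OC)C[C@H](C)[C@@H](OC)c1cc(O[Si](C(C)C)(C(C)C)C(C)C)cc(N=C(c2ccccc2)c2ccccc2)c1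
F4 | step 32 | anilino ester | CCOC(=O)/C(C)=C\C#C[C@H](OC)[C@@H](O[Si](CC)(CC)CC)/C(C)=C\[C@H](C)[C@@H](OC)[C@@H](OC)C[C@H](C)[C@@H](OC)c1cc(O[Si](C(C)C)(C(C)C)C(C)C)cc(N)c1
F5 | step 32 | seco amino acid | OC(=O)/C(C)=C\C#C[C@H](OC)[C@@H](O[Si](CC)(CC)CC)/C(C)=C\[C@H](C)[C@@H](OC)[C@@H](OC)C[C@H](C)[C@@H](OC)c1cc(O[Si](C(C)C)(C(C)C)C(C)C)cc(N)c1
F6 | step 37 | quinone monoketal (dimethyl ketal at C21, C18=O) | CO[C@H]1[C@@H](OC)C[C@H](C)[C@@H](OC)C2=CC(=O)C=C(C2(OC)OC)NC(=O)/C(C)=C\C=C/[C@H](OC)[C@@H](OC(N)=O)/C(C)=C\[C@@H]1C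
F7 | step 8 | (1S,2S,4S)-5-(tert-butyldimethylsilyloxy)-1-Ar-4-methoxy-2-methylpentan-1-ol | CC(C)(C)[Si](C)(C)OC[C@@H](OC)C[C@H](C)[C@H](O)c1cc(O[Si](C(C)C)(C(C)C)C(C)C)cc(Cl)c1
F8 | step 8 | (1R,2S,4S)-5-(tert-butyldimethylsilyloxy)-1-Ar-4-methoxy-2-methylpentyl 4-nitrobenzoate | CC(C)(C)[Si](C)(C)OC[C@@H](OC)C[C@H](C)[C@@H](OC(=O)c1ccc(cc1)[N+](=O)[O-])c1cc(O[Si](C(C)C)(C(C)C)C(C)C)cc(Cl)c1
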